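The readings were generated by integration from invented constants.

A flat yield curve tempts one to call it an equilibrium, yet a flat curve with its substrate at zero may be a flask that has stopped. The midnight run is the flask asked about, followed so far.

| setting | midnight | summer | flask |
|---|---|---|---|
| substrate | 2 M | 1.3 M | 2.0 M |
| temperature | 35 °C | 35 °C | 35 °C |
| remark | the very flask that is asked about, followed so far | run made earlier |  |
| time |  |  | 5.0 d |

| run | time / h | ring / % | substrate / % |
|---|---|---|---|
| midnight | 8.00 | 36 | 19 |
| midnight | 25.0 | 45 | 3 |
| midnight | 40.0 | 41 | 0 |
| midnight | 60.0 | 42 | 0 |
| midnight | 96.0 | 45 | 0 |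
| midnight | 120 | 41 | 0 |
| summer | 2.00 | 17 | 63 |
| summer | 3.00 | 20 | 55 |
| summer | 6.00 | 33 | 31 |
| summer | 10.0 | 44 | 18 |
| summer | 15.0 | 47 | 7 |
| summer | 25.0 | 51 | 1 |

(readings scatter by 1.5 percentage points)

- Wednesday's: change nothing and wait 5.0 d more
- Thursday's: at 5.0 d take out 90% of the ring then present, then wait 5.0 d
- Tuesday's: at 5.0 d raise the temperature by 20 K, then wait 5.0 d

- ring, in percent of the substrate first charged, at 5.0 d
- what to do for the largest gain in ring; "none" if nothing gains more than 2 percentage points (Wednesday's / Thursday's / Tuesday's / none)
- ring present, with what was taken out counted in, in percent of the substrate first charged, after Thursday's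
- ring present, with what was taken out counted in, in percent of the substrate first charged, after Tuesday's

- what is taken out of ring is counted as made
- the numbers in the tables scatter by 1.5 percentage points (one standard deviation)
- the earlier runs do not show what temperature does; that part of a forecast is a guess

I let substrate go to ring at first order and to loss at second order. Dividing the two rates and integrating down to no substrate gave the final ring share as ln(1 + B)/B, where B is proportional to the charge. The midnight plateau from 25.0 h on averaged 42.8%, and solving by iteration gave B = 3.53. This is my competition number, a selectivity factor read from the midnight plateau: how many times faster substrate is lost than it becomes ring at the start of the midnight run.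

Scaled to the summer charge, B became 2.29 and gave 52.0%, close to the 51% read at 25.0 h. One number was not enough for the course, though. For the 63% substrate read at 2.00 h of the summer run it gave 13.0% ring, and the reading of 17% stood higher. Midnight substrate read 0% at 120 h with ring flat, so I took the flask as stopped and reckoned 42.8% for now and after either intervention, with best "none"; the part about heat was a guess.

The forecast stood near mine with 43% now but parted from it after that: best Thursday's, 69% after Thursday's and 51% after Tuesday's, on the reading “The plateau is then equilibrium, not exhaustion”.

The flask gave 43.2% now, best none, 43.2% after Thursday's and 43.2% after Tuesday's.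

    substrate → ring (k = 0.110 h⁻¹, Ea = 104 kJ mol⁻¹)
    2 substrate → open dimer (k = 0.0500 M⁻¹ h⁻¹, Ea = 87.0 kJ mol⁻¹)
    substrate + ring → side product (k = 0.0380 M⁻¹ h⁻¹, Ea = 87.0 kJ mol⁻¹)
    (constants at 35 °C)

Scaled to the neighbouring flask charged with 0.80 M, my B becomes 1.41, and the same formula gives 62.4% ring. That flask held 63.5% ring at 120 h, with substrate at 0% and open dimer at 23.8%.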